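## Structural features

The target is a bis-isoflavonoid built from two chroman units and two further benzene rings. Unit 1 is a 7-hydroxychroman (ring A fused to the pyran ring C: O1, C2, C3, C4, C4a, C8a) with the 2-hydroxy-4-methoxyphenyl ring B on C3 and the central ring D on C4. Ring D is a 1,2,4,5-tetrasubstituted benzene with a methoxy group ortho and a hydroxyl para to the C4 attachment, and, next to that hydroxyl, C3 of unit 2, a 7-hydroxychroman (ring E with its own pyran ring). There are three stereocentres: C3 (S) and C4 (R) of unit 1 are adjacent and hold their aryl groups trans, whereas C3 (S) of unit 2 is insulated from them by ring D. The fragile features are four free phenols on electron-rich rings and the doubly benzylic C4–H; C2, C3 and C4 carry no heteroatom or carbonyl handle. The real difficulty is the absolute configuration of the trans-3,4-diaryl pair on an otherwise unfunctionalised pyran ring, together with the need to tell six phenolic oxygens apart. The key step exploits that ring C is the formal [4+2] adduct of a cationic 2-oxadiene (C4a=C8a of ring A, O1 and C2 as an aryloxymethyl cation) with the C3=C4 double bond of an (E)-stilbene of rings B and D, and that the para oxygen and ortho methoxy group of ring D stabilise positive charge at C4.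

## Logic of the disconnections

**24 to 23 to 22.** The bonds cut are the three O–benzyl bonds on rings A, D and E and the O–pivaloyl bond on ring B. The phenols cannot be free in a cationic step, and the ring B oxygen must be an ester there, both to lower the donor power of ring B and to keep its oxygen from capturing a cation at C4. Nothing is gained in skeleton, but only two deprotections remain after the key step. The forward steps must cleave the ester (methoxide, no hydride reagent) and the benzyl ethers (hydrogenolysis) without touching the non-benzylic ring C–O bonds or C3 and C4.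

**22 to 21 and 2.** The bonds cut are C2–C3 and C4–C4a. Cutting here removes ring C and both adjacent stereocentres at once and divides the molecule into a costly alkene, 21, and a one-step C1 acetal, 2. The forward step demands four things:
- ionisation of 2 only towards the aryloxymethyl cation;
- C–C bond formation at the alkene carbon that bears ring B;
- face selection at C3 by a chiral counteranion;
- ring closure on ring A para to its benzyloxy group.

**21 to 20 and 5.** The bond cut is the one between C1 of ring D and the alkene carbon. A Heck reaction delivers the (E)-geometry directly and uses the bromine present since 6. The gain is that unit 2 with ring D and ring B become separate fragments. The forward step needs oxidative addition into an electron-rich aryl bromide and a base that leaves the aryl ester alone.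

**5 to 4 to 3.** The bonds cut are the terminal C=C (Wittig methylenation) and the O–acyl bond. This leads back to a commercial salicylaldehyde in two steps. The ylide must react at the formyl group and not at the hindered ester.

**2 to 1.** The bond cut is O–CH2 of the acetal. One alkylation of a commercial phenol with chloromethyl pivalate gives the acetal and avoids chloromethyl methyl ether. The phenoxide must attack the CH2Cl carbon and not the pivaloyl carbonyl.

**20 to 18 (through 19).** The bond cut is O1–C2 of unit 2. Closing the pyran ring by O-alkylation leaves the C3 stereocentre untouched. The forward step needs a free phenoxide and an activated primary carbon in the same molecule, obtained by mesylation and fluoride desilylation in one flask.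

**18 to 17 to 12 and 16.** The bonds cut are the acyl–N bond of the auxiliary (reductively) and the C3–C4 bond of unit 2. An auxiliary-controlled enolate benzylation is the most reliable way to set the lone stereocentre of unit 2 on a small molecule. It divides unit 2 into a ring D arylacetyl unit and a ring E benzylic bromide. The forward step needs a reactive but labile electron-rich benzylic bromide and a product that does not epimerise.

**12 to 10 to 8 to 7 to 6.** The bonds cut are the N–acyl bond, the enol ether C=C (one-carbon homologation of the aldehyde) and the O–benzyl bond. The homologation puts the former aldehyde carbon at C3 of unit 2 without cyanide or diazomethane. The arylacetaldehyde stage must not be isolated.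

**16 to 15 to 14 to 13.** The bonds cut are C–Br, the carbinol C–H (reduction) and O–Si. The silyl group distinguishes the ring E oxygen that will become O1 from the one kept as benzyl ether. It must not migrate to the benzylic oxygen and must leave with fluoride.

## Other disconnections considered

**Alternative 1:** o-quinone methide plus arylacetyl enolate.
- Cut: C3–C4 and O1–C2 of ring C, with C2 at the lactone oxidation level.
- Forward key step: base would release the o-quinone methide A4 from the sulfone A2. The arylacetic acid A3, activated as its mixed pivalic anhydride, would be converted by benzotetramisole into a chiral ammonium enolate, which would add to A4 and lactonise to the trans dihydrocoumarin A1.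
- In favour: the polarity of the partners fixes which carbon carries which ring, so no electronic bias between rings B and D is needed. On this point it is better than the chosen plan. Both stereocentres arise in one catalytic step, which is equal to the chosen plan. The reaction class has closer precedent, which is also better.
- Against: A1 has a carbonyl at C2, so reduction to a diol and re-closure of ring C are needed to reach A7, two extra operations with a hydride reagent. C3 of A1 is alpha to the lactone carbonyl and can epimerise under the basic conditions. A2 needs formylation of the ring D bromide and a regioselective three-component sulfone condensation on ring A. A3 needs its own homologation.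
- Comparison: mechanistically this is enolate chemistry instead of a free benzylic cation, so arene alkylation and alkene protonation do not threaten it. Structurally it delivers the wrong oxidation state at C2. In step count it is estimated at three to four steps longer.

**Alternative 2:** chalcone to isoflavone for unit 2.
- Cut: in unit 2, the bond between ring D and C3 and the O1–C2 bond, so that unit 2 is built last on a ring D already carrying unit 1.
- Forward key step: Tl(NO3)3 (trivalent thallium) in methanol would add to the alkene of the chalcone A6. Ring D would shift from the beta to the alpha carbon as thallium leaves, and acid would close the keto acetal to the isoflavone A5.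
- In favour: A6 comes from a simple aldol condensation. The electron-rich ring D is a good migrating group. The skeleton of unit 2 is reached in fewer steps than by the auxiliary route, so on step count for the skeleton it is better.
- Against: A5 is flat at C3 of unit 2 and carries C4=O and C2=C3. The stereocentre would have to be set afterwards by asymmetric reduction and the carbonyl removed, at least three further steps on the heaviest intermediate. Thallium is highly toxic. The oxidant would meet the electron-rich rings and the doubly benzylic C4–H of unit 1.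
- Comparison: this alternative does not touch the problem of unit 1 and only reverses the order of assembly. The chosen plan sets C3 of unit 2 early, on a small molecule, by a dependable method. The ring D aldehyde building block is equal in both plans. Overall step count is judged about equal once the reductions are added.

**Alternative 3:** benzylic cation cycloalkylation of ring A.
- Cut: C4–C4a only.
- Forward key step: Sc(OTf)3 would ionise the C4 carbinol of A8 (either epimer). The cation, stabilised by ring D, would be attacked by ring A para to its benzyloxy group, closing ring C to A7 with the aryl groups trans.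
- In favour: the cation is formed at a defined carbon, so there is no regiochemical question and no intermolecular competition. On these points it is better than the chosen plan. The reaction type is known. C3 can be set beforehand by an auxiliary aldol, so the absolute configuration is more secure. A7 needs only one hydrogenolysis, one step fewer after the key step.
- Against: C2–C3, C3–C4 and the C3 stereocentre must be built linearly first (arylacetic acid, aldol, reduction, etherification), about five more steps in total. With a benzyloxy group on ring B, that oxygen can capture the C4 cation in a five-membered closure with loss of benzyl.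
- Comparison: the cation and the trans-selective ring closure are the same as in the chosen plan, so the two are equal there. The chosen plan is more convergent and shorter but rests on an unprecedented step. A variant of this alternative with a pivalate on ring B is kept as the fallback for the key step.

Key step: step 15

Remark: the formaldehyde acetal is used as the pivaloyloxymethyl ether 2 rather than a methoxymethyl ether, because a mixed aryl methyl acetal is expected to ionise with loss of the aryloxy group. Ring A, O1 and the acetal carbon are unchanged.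
Remark: the sense of induction of the chiral acid cannot be assigned in advance; the catalyst enantiomer is chosen so that 22 is formed.
Remark: 13 is taken as a catalogue compound.

## Route

Step 1
Reactants: 1 3-(benzyloxy)phenol
Product: 2 [3-(benzyloxy)phenoxy]methyl pivalate
Conditions: chloromethyl pivalate, K2CO3, NaI (cat.), DMF, 40 °C
Reagents that add atoms: chloromethyl pivalate, CC(C)(C)C(=O)OCCl
Why: Williamson-type O-alkylation of the phenoxide with iodide catalysis; the hindered pivaloyl carbonyl resists acyl transfer, and the reagent replaces chloromethyl methyl ether.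

Step 2
Reactants: 3 2-hydroxy-4-methoxybenzaldehyde
Product: 4 2-formyl-5-methoxyphenyl pivalate
Conditions: PivCl, Et3N, DMAP (cat.), CH2Cl2, 0 °C to rt
Reagents that add atoms: pivaloyl chloride, CC(C)(C)C(=O)Cl
Why: DMAP-catalysed acylation of the hydrogen-bonded phenol; the pivalate is chosen to survive the ylide and amine base of later steps.

Step 3
Reactants: 4 2-formyl-5-methoxyphenyl pivalate
Product: 5 5-methoxy-2-vinylphenyl pivalate
Conditions: Ph3PCH3Br, KOtBu, THF, 0 °C
Reagents that add atoms: methyltriphenylphosphonium bromide, C[P+](c1ccccc1)(c1ccccc1)c1ccccc1.[Br-]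
Why: Wittig methylenation; the aldehyde is far more electrophilic than the hindered aryl ester, so one equivalent of ylide at low temperature should react at the formyl group only.

Step 4
Reactants: 6 5-bromo-2-hydroxy-4-methoxybenzaldehyde
Product: 7 2-(benzyloxy)-5-bromo-4-methoxybenzaldehyde
Conditions: BnBr, K2CO3, DMF, 60 °C
Reagents that add atoms: benzyl bromide, BrCc1ccccc1
Why: Williamson benzylation of the phenol.

Step 5
Reactants: 7 2-(benzyloxy)-5-bromo-4-methoxybenzaldehyde
Product: 8 1-(benzyloxy)-4-bromo-5-methoxy-2-(2-methoxyvinyl)benzene (E/Z mixture)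
Conditions: Ph3P(CH2OMe)Cl, KOtBu, THF, 0 °C to rt
Reagents that add atoms: (methoxymethyl)triphenylphosphonium chloride, COC[P+](c1ccccc1)(c1ccccc1)c1ccccc1.[Cl-]
Why: Wittig methoxymethylenation installs the extra carbon of the arylacetic acid; the alkene geometry is irrelevant.

Step 6
Reactants: 8 1-(benzyloxy)-4-bromo-5-methoxy-2-(2-methoxyvinyl)benzene
Product: 10 [2-(benzyloxy)-5-bromo-4-methoxyphenyl]acetic acid, via arylacetaldehyde 9 (not isolated)
Conditions: 2 M HCl, THF, 40 °C; then NaClO2, NaH2PO4, 2-methyl-2-butene, t-BuOH/H2O, 0 °C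
Reagents that add atoms: water, O; sodium chlorite, [Na+].[O-]Cl=O
Why: acid hydrolysis of the enol ether followed at once by Pinnick oxidation, so the enolisable arylacetaldehyde is never handled; the alkene scavenger protects the electron-rich ring from hypochlorite.

Step 7
Reactants: 10 [2-(benzyloxy)-5-bromo-4-methoxyphenyl]acetic acid
Product: 12 (S)-4-benzyl-3-{[2-(benzyloxy)-5-bromo-4-methoxyphenyl]acetyl}oxazolidin-2-one, via mixed pivalic anhydride 11 (not isolated)
Conditions: PivCl, Et3N, THF, −20 °C; then (S)-4-benzyl-2-oxazolidinone, LiCl, rt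
Reagents that add atoms: (S)-4-benzyl-2-oxazolidinone, O=C1N[C@@H](Cc2ccccc2)CO1
Why: N-acylation of the oxazolidinone through the mixed anhydride, with attack at the less hindered carbonyl.

Step 8
Reactants: 13 4-(benzyloxy)-2-hydroxybenzaldehyde
Product: 14 4-(benzyloxy)-2-(triisopropylsilyloxy)benzaldehyde
Conditions: i-Pr3SiCl, imidazole, DMF, rt
Reagents that add atoms: chlorotriisopropylsilane, CC(C)[Si](Cl)(C(C)C)C(C)C
Why: silylation of the phenol; the bulky silyl group resists O-to-O migration to the benzylic alkoxide of step 9 and leaves with fluoride in step 13.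

Step 9
Reactants: 14 4-(benzyloxy)-2-(triisopropylsilyloxy)benzaldehyde
Product: 15 [4-(benzyloxy)-2-(triisopropylsilyloxy)phenyl]methanol
Conditions: NaBH4, MeOH/THF, −10 °C
Reagents that add atoms: none
Why: borohydride reduction of the aldehyde, run cold to suppress silyl migration.

Step 10
Reactants: 15 [4-(benzyloxy)-2-(triisopropylsilyloxy)phenyl]methanol
Product: 16 [5-(benzyloxy)-2-(bromomethyl)phenoxy]triisopropylsilane
Conditions: CBr4, PPh3, CH2Cl2, 0 °C; used crude at once
Reagents that add atoms: carbon tetrabromide, BrC(Br)(Br)Br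
Why: Appel bromination under neutral conditions; the electron-rich benzylic bromide is labile and is therefore not chromatographed or stored.

Step 11
Reactants: 12 (S)-4-benzyl-3-{[2-(benzyloxy)-5-bromo-4-methoxyphenyl]acetyl}oxazolidin-2-one; 16 [5-(benzyloxy)-2-(bromomethyl)phenoxy]triisopropylsilane
Product: 17 (S)-4-benzyl-3-{(2S)-3-[4-(benzyloxy)-2-(triisopropylsilyloxy)phenyl]-2-[2-(benzyloxy)-5-bromo-4-methoxyphenyl]propanoyl}oxazolidin-2-one
Conditions: NaN(SiMe3)2, THF, −78 °C; then 16, −78 to −30 °C
Reagents that add atoms: none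
Why: Evans alkylation; the chelated (Z)-sodium enolate is benzylated on the face opposite the 4-benzyl group of the auxiliary, which sets C3 of unit 2 as (S), and allylic strain in the product disfavours its re-enolisation.

Step 12
Reactants: 17 (S)-4-benzyl-3-{(2S)-3-[4-(benzyloxy)-2-(triisopropylsilyloxy)phenyl]-2-[2-(benzyloxy)-5-bromo-4-methoxyphenyl]propanoyl}oxazolidin-2-one
Product: 18 (2S)-3-[4-(benzyloxy)-2-(triisopropylsilyloxy)phenyl]-2-[2-(benzyloxy)-5-bromo-4-methoxyphenyl]propan-1-ol
Conditions: LiBH4, MeOH (1 equiv), THF, 0 °C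
Reagents that add atoms: none
Why: reductive removal of the auxiliary to the primary alcohol without touching the stereocentre, the aryl bromide or the silyl ether; the auxiliary is recovered.

Step 13
Reactants: 18 (2S)-3-[4-(benzyloxy)-2-(triisopropylsilyloxy)phenyl]-2-[2-(benzyloxy)-5-bromo-4-methoxyphenyl]propan-1-ol
Product: 20 (3S)-7-(benzyloxy)-3-[2-(benzyloxy)-5-bromo-4-methoxyphenyl]chroman, via mesylate 19 (not isolated)
Conditions: MsCl (1.05 equiv), Et3N, THF, 0 °C; then Bu4NF, THF, 50 °C
Reagents that add atoms: none
Why: mesylation of the primary alcohol, then fluoride desilylation frees the phenoxide, which closes the pyran ring by intramolecular Williamson etherification (6-exo-tet); the stereocentre is not involved.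

Step 14
Reactants: 20 (3S)-7-(benzyloxy)-3-[2-(benzyloxy)-5-bromo-4-methoxyphenyl]chroman; 5 5-methoxy-2-vinylphenyl pivalate
Product: 21 2-[(E)-2-{4-(benzyloxy)-5-[(3S)-7-(benzyloxy)chroman-3-yl]-2-methoxyphenyl}vinyl]-5-methoxyphenyl pivalate
Conditions: Pd2(dba)3, [HP(t-Bu)3]BF4, Cy2NMe, 1,4-dioxane, 80 °C
Reagents that add atoms: none
Why: Heck reaction; zerovalent palladium with the bulky electron-rich phosphine inserts into the electron-rich aryl bromide, and arylation of the terminal alkene carbon with syn beta-hydride elimination gives the (E)-stilbene while the hindered amine leaves the pivalate intact.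

Step 15
Reactants: 21 2-[(E)-2-{4-(benzyloxy)-5-[(3S)-7-(benzyloxy)chroman-3-yl]-2-methoxyphenyl}vinyl]-5-methoxyphenyl pivalate; 2 [3-(benzyloxy)phenoxy]methyl pivalate
Product: 22 2-[(3S,4R)-7-(benzyloxy)-4-{4-(benzyloxy)-5-[(3S)-7-(benzyloxy)chroman-3-yl]-2-methoxyphenyl}chroman-3-yl]-5-methoxyphenyl pivalate
Conditions: chiral imidodiphosphorimidate acid (BINOL-derived, N-triflyl, 3,3′-diaryl; 5 mol %, the enantiomer that gives the 3S,4R ring), 2 (1.5 equiv, syringe pump), 5 Å MS, CH2Cl2/toluene, −60 °C
Reagents that add atoms: none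
Why: Proposed new method: the confined chiral acid protonates the acylal carbonyl of 2 and pivalic acid leaves, giving the aryloxymethyl cation (ring A, O1, C2) as a contact ion pair with the chiral anion; carboxylate is the only group that can leave, so the sense of ionisation is unambiguous. The cationic carbon adds to the alkene carbon of 21 that bears ring B, because the charge then develops next to ring D (para benzyloxy, ortho methoxy) rather than next to ring B, whose ortho pivalate is an acceptor; this forms C2–C3 and sets C3, with the face chosen by the counteranion since the stereocentre of unit 2 is too remote to matter. The benzylic cation at C4 is then captured by ring A at the carbon para to its benzyloxy group in a six-membered Friedel–Crafts closure (6-endo with respect to the arene pi bond), forming C4–C4a in a stepwise cationic [4+2]. C4 is set relative to C3 by this ring closure: a chair-like transition state with both aryl groups pseudo-equatorial, together with the (E)-geometry, gives the trans (3S,4R) ring. Loss of the arenium proton returns the acid, so no silyl reagent or other pi-nucleophilic additive is present. The closest known reaction types are the achiral Lewis-acid-promoted oxa-Povarov [4+2] of aryl oxocarbenium ions with alkenes and asymmetric Prins reactions of formaldehyde with styrenes under confined chiral Brønsted acid catalysis. The step needs the alkene to outcompete the alkoxyarene rings as nucleophile (slow addition of 2 keeps the cation concentration low) and para rather than ortho closure on ring A (the position between the two oxygens is the more hindered).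

Step 16
Reactants: 22 2-[(3S,4R)-7-(benzyloxy)-4-{4-(benzyloxy)-5-[(3S)-7-(benzyloxy)chroman-3-yl]-2-methoxyphenyl}chroman-3-yl]-5-methoxyphenyl pivalate
Product: 23 2-[(3S,4R)-7-(benzyloxy)-4-{4-(benzyloxy)-5-[(3S)-7-(benzyloxy)chroman-3-yl]-2-methoxyphenyl}chroman-3-yl]-5-methoxyphenol
Conditions: NaOMe, MeOH/THF, 40 °C; AcOH
Reagents that add atoms: none
Why: methanolysis (transesterification) of the aryl pivalate by methoxide; no stereocentre is acidic enough to be at risk and a pyrophoric hydride is avoided.

Step 17
Reactants: 23 2-[(3S,4R)-7-(benzyloxy)-4-{4-(benzyloxy)-5-[(3S)-7-(benzyloxy)chroman-3-yl]-2-methoxyphenyl}chroman-3-yl]-5-methoxyphenol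
Product: 24 (3S,4R)-4-{4-hydroxy-5-[(3S)-7-hydroxychroman-3-yl]-2-methoxyphenyl}-3-(2-hydroxy-4-methoxyphenyl)chroman-7-ol
Conditions: H2 (1 atm), Pd/C, EtOAc/MeOH, rt
Reagents that add atoms: none
Why: hydrogenolysis of the three aryl benzyl ethers; the chroman C–O bonds are not benzylic and the diarylmethine C4–H is inert, so only the protecting groups should be lost.

## Compound list

1 | 3-(benzyloxy)phenol | Oc1cccc(OCc2ccccc2)c1 | starting material
2 | [3-(benzyloxy)phenoxy]methyl pivalate | CC(C)(C)C(=O)OCOc1cccc(OCc2ccccc2)c1 | intermediate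
3 | 2-hydroxy-4-methoxybenzaldehyde | COc1ccc(C=O)c(O)c1 | starting material
4 | 2-formyl-5-methoxyphenyl pivalate | COc1ccc(C=O)c(OC(=O)C(C)(C)C)c1 | intermediate
5 | 5-methoxy-2-vinylphenyl pivalate | COc1ccc(C=C)c(OC(=O)C(C)(C)C)c1 | intermediate
6 | 5-bromo-2-hydroxy-4-methoxybenzaldehyde | COc1cc(O)c(C=O)cc1Br | starting material
7 | 2-(benzyloxy)-5-bromo-4-methoxybenzaldehyde | COc1cc(OCc2ccccc2)c(C=O)cc1Br | intermediate
8 | 1-(benzyloxy)-4-bromo-5-methoxy-2-(2-methoxyvinyl)benzene (E/Z mixture) | COC=Cc1cc(Br)c(OC)cc1OCc1ccccc1 | intermediate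
9 | [2-(benzyloxy)-5-bromo-4-methoxyphenyl]acetaldehyde | O=CCc1cc(Br)c(OC)cc1OCc1ccccc1 | intermediate
10 | [2-(benzyloxy)-5-bromo-4-methoxyphenyl]acetic acid | OC(=O)Cc1cc(Br)c(OC)cc1OCc1ccccc1 | intermediate
11 | [2-(benzyloxy)-5-bromo-4-methoxyphenyl]acetic pivalic anhydride | CC(C)(C)C(=O)OC(=O)Cc1cc(Br)c(OC)cc1OCc1ccccc1 | intermediate
12 | (S)-4-benzyl-3-{[2-(benzyloxy)-5-bromo-4-methoxyphenyl]acetyl}oxazolidin-2-one | O=C(Cc1cc(Br)c(OC)cc1OCc1ccccc1)N1[C@@H](Cc2ccccc2)COC1=O | intermediate
13 | 4-(benzyloxy)-2-hydroxybenzaldehyde | O=Cc1ccc(OCc2ccccc2)cc1O | starting material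
14 | 4-(benzyloxy)-2-(triisopropylsilyloxy)benzaldehyde | O=Cc1ccc(OCc2ccccc2)cc1O[Si](C(C)C)(C(C)C)C(C)C | intermediate
15 | [4-(benzyloxy)-2-(triisopropylsilyloxy)phenyl]methanol | OCc1ccc(OCc2ccccc2)cc1O[Si](C(C)C)(C(C)C)C(C)C | intermediate
16 | [5-(benzyloxy)-2-(bromomethyl)phenoxy]triisopropylsilane | BrCc1ccc(OCc2ccccc2)cc1O[Si](C(C)C)(C(C)C)C(C)C | intermediate
17 | (S)-4-benzyl-3-{(2S)-3-[4-(benzyloxy)-2-(triisopropylsilyloxy)phenyl]-2-[2-(benzyloxy)-5-bromo-4-methoxyphenyl]propanoyl}oxazolidin-2-one | O=C([C@@H](Cc1ccc(OCc2ccccc2)cc1O[Si](C(C)C)(C(C)C)C(C)C)c1cc(Br)c(OC)cc1OCc1ccccc1)N1[C@@H](Cc2ccccc2)COC1=O | intermediate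
18 | (2S)-3-[4-(benzyloxy)-2-(triisopropylsilyloxy)phenyl]-2-[2-(benzyloxy)-5-bromo-4-methoxyphenyl]propan-1-ol | OC[C@@H](Cc1ccc(OCc2ccccc2)cc1O[Si](C(C)C)(C(C)C)C(C)C)c1cc(Br)c(OC)cc1OCc1ccccc1 | intermediate
19 | (2S)-3-[4-(benzyloxy)-2-(triisopropylsilyloxy)phenyl]-2-[2-(benzyloxy)-5-bromo-4-methoxyphenyl]propyl methanesulfonate | CS(=O)(=O)OC[C@@H](Cc1ccc(OCc2ccccc2)cc1O[Si](C(C)C)(C(C)C)C(C)C)c1cc(Br)c(OC)cc1OCc1ccccc1 | intermediate
20 | (3S)-7-(benzyloxy)-3-[2-(benzyloxy)-5-bromo-4-methoxyphenyl]chroman | COc1cc(OCc2ccccc2)c([C@H]2COc3cc(OCc4ccccc4)ccc3C2)cc1Br | intermediate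
21 | 2-[(E)-2-{4-(benzyloxy)-5-[(3S)-7-(benzyloxy)chroman-3-yl]-2-methoxyphenyl}vinyl]-5-methoxyphenyl pivalate | COc1ccc(/C=C/c2cc([C@H]3COc4cc(OCc5ccccc5)ccc4C3)c(OCc3ccccc3)cc2OC)c(OC(=O)C(C)(C)C)c1 | intermediate
22 | 2-[(3S,4R)-7-(benzyloxy)-4-{4-(benzyloxy)-5-[(3S)-7-(benzyloxy)chroman-3-yl]-2-methoxyphenyl}chroman-3-yl]-5-methoxyphenyl pivalate | COc1ccc([C@H]2COc3cc(OCc4ccccc4)ccc3[C@@H]2c2cc([C@H]3COc4cc(OCc5ccccc5)ccc4C3)c(OCc3ccccc3)cc2OC)c(OC(=O)C(C)(C)C)c1 | intermediate
23 | 2-[(3S,4R)-7-(benzyloxy)-4-{4-(benzyloxy)-5-[(3S)-7-(benzyloxy)chroman-3-yl]-2-methoxyphenyl}chroman-3-yl]-5-methoxyphenol | COc1ccc([C@H]2COc3cc(OCc4ccccc4)ccc3[C@@H]2c2cc([C@H]3COc4cc(OCc5ccccc5)ccc4C3)c(OCc3ccccc3)cc2OC)c(O)c1 | intermediate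
24 | (3S,4R)-4-{4-hydroxy-5-[(3S)-7-hydroxychroman-3-yl]-2-methoxyphenyl}-3-(2-hydroxy-4-methoxyphenyl)chroman-7-ol | COc1ccc([C@H]2COc3cc(O)ccc3[C@@H]2c2cc([C@H]3COc4cc(O)ccc4C3)c(O)cc2OC)c(O)c1 | target

## Step count and risks

Total step count: 17. Longest linear sequence: 11 steps (steps 4, 5, 6, 7, 11, 12, 13, 14, 15, 16, 17).

**Step 15 (key step, proposed new method).**
- What may go wrong:
  - alkylation of the alkoxyarene rings of 2, 21 or 22 by the aryloxymethyl cation instead of the alkene, leading to diarylmethane oligomers, because these rings are nucleophiles of similar strength;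
  - protonation of the electron-rich stilbene by the strong acid, with dimerisation or loss of geometry;
  - insufficient facial discrimination, because the cation is small and the counteranion has little to hold on to;
  - partial C–C bond formation at the other alkene carbon, because the para methoxy group of ring B also stabilises a cation;
  - loss of a proton from the C4 cation before ring closure.
- Fallback (known chemistry): the ring is closed through a preformed carbinol, setting out from 20, 4 and 1 and coming back to the route at 22. Bromine–lithium exchange on 20 (n-BuLi, THF, −78 °C) and DMF would give 4-(benzyloxy)-5-[(3S)-7-(benzyloxy)chroman-3-yl]-2-methoxybenzaldehyde F1. Aldehyde 4 would be homologated as in steps 5 and 6 through 5-methoxy-2-(2-methoxyvinyl)phenyl pivalate F2 to [4-methoxy-2-(pivaloyloxy)phenyl]acetic acid F3, and attached as in step 7, but to (R)-4-benzyl-2-oxazolidinone, to give (R)-4-benzyl-3-{[4-methoxy-2-(pivaloyloxy)phenyl]acetyl}oxazolidin-2-one F4. Boron aldol addition of F4 to F1 (Bu2BOTf, i-Pr2NEt, CH2Cl2, −78 °C) should give the syn aldol (R)-4-benzyl-3-[(2R,3R)-3-{4-(benzyloxy)-5-[(3S)-7-(benzyloxy)chroman-3-yl]-2-methoxyphenyl}-3-hydroxy-2-[4-methoxy-2-(pivaloyloxy)phenyl]propanoyl]oxazolidin-2-one F5, which fixes the future C3. Brief LiBH4 reduction (THF, 0 °C; the hindered aryl ester is expected to survive) would give 5-methoxy-2-[(1R,2S)-1-{4-(benzyloxy)-5-[(3S)-7-(benzyloxy)chroman-3-yl]-2-methoxyphenyl}-1,3-dihydroxypropan-2-yl]phenyl pivalate F6. Mitsunobu etherification of its primary hydroxyl with 1 (PPh3, DIAD, THF) would give 5-methoxy-2-[(1R,2S)-3-[3-(benzyloxy)phenoxy]-1-{4-(benzyloxy)-5-[(3S)-7-(benzyloxy)chroman-3-yl]-2-methoxyphenyl}-1-hydroxypropan-2-yl]phenyl pivalate F7. Sc(OTf)3 in MeCN would ionise the carbinol and close ring C trans by Friedel–Crafts cycloalkylation to 22; the carbinol configuration is lost in the cation and does not matter.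

**Step 11.**
- What may go wrong: decomposition of the benzylic bromide by ionisation or by desilylation to a quinone methide before it is alkylated, and partial epimerisation of the alpha-aryl centre if excess base is present.
- Fallback: the stereocentre is set by asymmetric hydrogenation instead of alkylation, setting out from 10 and 13 and returning at 20. Perkin condensation (Ac2O, Et3N, 110 °C) would give 7-(benzyloxy)-3-[2-(benzyloxy)-5-bromo-4-methoxyphenyl]-2H-chromen-2-one F8. Reduction with i-Bu2AlH (CH2Cl2, −78 to 0 °C) would give 5-(benzyloxy)-2-{(1Z)-2-[2-(benzyloxy)-5-bromo-4-methoxyphenyl]-3-hydroxyprop-1-en-1-yl}phenol F9. Mitsunobu ring closure (PPh3, DIAD) would give 7-(benzyloxy)-3-[2-(benzyloxy)-5-bromo-4-methoxyphenyl]-2H-chromene F10. Hydrogenation with a chiral iridium complex [Ir(cod)(L)][B(C6H3(CF3)2)4] (L a chiral phosphine–oxazoline, enantiomer chosen for the (S) product; H2, CH2Cl2) would give 20.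

**Step 14.**
- What may go wrong: slow oxidative addition into the electron-rich, ortho-substituted aryl bromide, with polymerisation of the styrene or loss of the pivalate on prolonged heating.
- Fallback: the alkene carbon is made the nucleophile, setting out from 5 and 20 and returning at 21. Cross-metathesis of 5 with vinylboronic acid pinacol ester (second-generation Grubbs catalyst RuCl2(H2IMes)(PCy3)(=CHPh), CH2Cl2, 40 °C) would give 5-methoxy-2-[(E)-2-(4,4,5,5-tetramethyl-1,3,2-dioxaborolan-2-yl)vinyl]phenyl pivalate F11. Suzuki–Miyaura coupling of F11 with 20 (Pd(dppf)Cl2, CsF, 1,4-dioxane, 80 °C) would give 21.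

**Step 13.**
- What may go wrong: sulfonylation of the liberated phenoxide by residual MsCl, or fluoride substitution or elimination at the mesylate, in the one-flask sequence.
- Fallback: redox condensation replaces the sulfonate displacement, setting out from 18 and returning at 20. Bu4NF (THF, 0 °C) would give 5-(benzyloxy)-2-{(2S)-2-[2-(benzyloxy)-5-bromo-4-methoxyphenyl]-3-hydroxypropyl}phenol F12, which would be closed by intramolecular Mitsunobu etherification (PPh3, DIAD, THF, 0 °C) to 20.

## Further compounds

F1 | step 15 | 4-(benzyloxy)-5-[(3S)-7-(benzyloxy)chroman-3-yl]-2-methoxybenzaldehyde | COc1cc(OCc2ccccc2)c([C@H]2COc3cc(OCc4ccccc4)ccc3C2)cc1C=O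
F2 | step 15 | 5-methoxy-2-(2-methoxyvinyl)phenyl pivalate (E/Z mixture) | COC=Cc1ccc(OC)cc1OC(=O)C(C)(C)C
F3 | step 15 | [4-methoxy-2-(pivaloyloxy)phenyl]acetic acid | COc1ccc(CC(=O)O)c(OC(=O)C(C)(C)C)c1
F4 | step 15 | (R)-4-benzyl-3-{[4-methoxy-2-(pivaloyloxy)phenyl]acetyl}oxazolidin-2-one | O=C(Cc1ccc(OC)cc1OC(=O)C(C)(C)C)N1[C@H](Cc2ccccc2)COC1=O
F5 | step 15 | (R)-4-benzyl-3-[(2R,3R)-3-{4-(benzyloxy)-5-[(3S)-7-(benzyloxy)chroman-3-yl]-2-methoxyphenyl}-3-hydroxy-2-[4-methoxy-2-(pivaloyloxy)phenyl]propanoyl]oxazolidin-2-one | O=C([C@H](c1ccc(OC)cc1OC(=O)C(C)(C)C)[C@@H](O)c1cc([C@H]2COc3cc(OCc4ccccc4)ccc3C2)c(OCc2ccccc2)cc1OC)N1[C@H](Cc2ccccc2)COC1=O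
F6 | step 15 | 5-methoxy-2-[(1R,2S)-1-{4-(benzyloxy)-5-[(3S)-7-(benzyloxy)chroman-3-yl]-2-methoxyphenyl}-1,3-dihydroxypropan-2-yl]phenyl pivalate | OC[C@H](c1ccc(OC)cc1OC(=O)C(C)(C)C)[C@@H](O)c1cc([C@H]2COc3cc(OCc4ccccc4)ccc3C2)c(OCc2ccccc2)cc1OC
F7 | step 15 | 5-methoxy-2-[(1R,2S)-3-[3-(benzyloxy)phenoxy]-1-{4-(benzyloxy)-5-[(3S)-7-(benzyloxy)chroman-3-yl]-2-methoxyphenyl}-1-hydroxypropan-2-yl]phenyl pivalate | C(Oc1cccc(OCc2ccccc2)c1)[C@H](c1ccc(OC)cc1OC(=O)C(C)(C)C)[C@@H](O)c1cc([C@H]2COc3cc(OCc4ccccc4)ccc3C2)c(OCc2ccccc2)cc1OC
F8 | step 11 | 7-(benzyloxy)-3-[2-(benzyloxy)-5-bromo-4-methoxyphenyl]-2H-chromen-2-one | COc1cc(OCc2ccccc2)c(-c2cc3ccc(OCc4ccccc4)cc3oc2=O)cc1Br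
F9 | step 11 | 5-(benzyloxy)-2-{(1Z)-2-[2-(benzyloxy)-5-bromo-4-methoxyphenyl]-3-hydroxyprop-1-en-1-yl}phenol | OC/C(=C\c1ccc(OCc2ccccc2)cc1O)c1cc(Br)c(OC)cc1OCc1ccccc1
F10 | step 11 | 7-(benzyloxy)-3-[2-(benzyloxy)-5-bromo-4-methoxyphenyl]-2H-chromene | COc1cc(OCc2ccccc2)c(C2=Cc3ccc(OCc4ccccc4)cc3OC2)cc1Br
F11 | step 14 | 5-methoxy-2-[(E)-2-(4,4,5,5-tetramethyl-1,3,2-dioxaborolan-2-yl)vinyl]phenyl pivalate | COc1ccc(/C=C/B2OC(C)(C)C(C)(C)O2)c(OC(=O)C(C)(C)C)c1
F12 | step 13 | 5-(benzyloxy)-2-{(2S)-2-[2-(benzyloxy)-5-bromo-4-methoxyphenyl]-3-hydroxypropyl}phenol | OC[C@@H](Cc1ccc(OCc2ccccc2)cc1O)c1cc(Br)c(OC)cc1OCc1ccccc1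
A1 | alternative 1 | (3S,4R)-7-(benzyloxy)-4-{4-(benzyloxy)-5-[(3S)-7-(benzyloxy)chroman-3-yl]-2-methoxyphenyl}-3-[2-(benzyloxy)-4-methoxyphenyl]chroman-2-one | COc1ccc([C@H]2C(=O)Oc3cc(OCc4ccccc4)ccc3[C@@H]2c2cc([C@H]3COc4cc(OCc5ccccc5)ccc4C3)c(OCc3ccccc3)cc2OC)c(OCc2ccccc2)c1
A2 | alternative 1 | 5-(benzyloxy)-2-[{4-(benzyloxy)-5-[(3S)-7-(benzyloxy)chroman-3-yl]-2-methoxyphenyl}(4-methylbenzenesulfonyl)methyl]phenol | Cc1ccc(S(=O)(=O)C(c2ccc(OCc3ccccc3)cc2O)c2cc([C@H]3COc4cc(OCc5ccccc5)ccc4C3)c(OCc3ccccc3)cc2OC)cc1
A3 | alternative 1 | [2-(benzyloxy)-4-methoxyphenyl]acetic acid | COc1ccc(CC(=O)O)c(OCc2ccccc2)c1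
A4 | alternative 1 | 3-(benzyloxy)-6-({4-(benzyloxy)-5-[(3S)-7-(benzyloxy)chroman-3-yl]-2-methoxyphenyl}methylidene)cyclohexa-2,4-dien-1-one | O=C1C=C(OCc2ccccc2)C=CC1=Cc1cc([C@H]2COc3cc(OCc4ccccc4)ccc3C2)c(OCc2ccccc2)cc1OC
A5 | alternative 2 | 7-(benzyloxy)-3-{2-(benzyloxy)-5-[(3S,4R)-7-(benzyloxy)-3-[2-(benzyloxy)-4-methoxyphenyl]chroman-4-yl]-4-methoxyphenyl}-4H-chromen-4-one | COc1ccc([C@H]2COc3cc(OCc4ccccc4)ccc3[C@@H]2c2cc(-c3coc4cc(OCc5ccccc5)ccc4c3=O)c(OCc3ccccc3)cc2OC)c(OCc2ccccc2)c1
A6 | alternative 2 | (E)-1-[4-(benzyloxy)-2-hydroxyphenyl]-3-{2-(benzyloxy)-5-[(3S,4R)-7-(benzyloxy)-3-[2-(benzyloxy)-4-methoxyphenyl]chroman-4-yl]-4-methoxyphenyl}prop-2-en-1-one | COc1ccc([C@H]2COc3cc(OCc4ccccc4)ccc3[C@@H]2c2cc(/C=C/C(=O)c3ccc(OCc4ccccc4)cc3O)c(OCc3ccccc3)cc2OC)c(OCc2ccccc2)c1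
A7 | alternative 3 | (3S,4R)-7-(benzyloxy)-4-{4-(benzyloxy)-5-[(3S)-7-(benzyloxy)chroman-3-yl]-2-methoxyphenyl}-3-[2-(benzyloxy)-4-methoxyphenyl]chroman | COc1ccc([C@H]2COc3cc(OCc4ccccc4)ccc3[C@@H]2c2cc([C@H]3COc4cc(OCc5ccccc5)ccc4C3)c(OCc3ccccc3)cc2OC)c(OCc2ccccc2)c1
A8 | alternative 3 | (2S)-3-[3-(benzyloxy)phenoxy]-1-{4-(benzyloxy)-5-[(3S)-7-(benzyloxy)chroman-3-yl]-2-methoxyphenyl}-2-[2-(benzyloxy)-4-methoxyphenyl]propan-1-ol (either C1 epimer) | COc1ccc([C@@H](COc2cccc(OCc3ccccc3)c2)C(O)c2cc([C@H]3COc4cc(OCc5ccccc5)ccc4C3)c(OCc3ccccc3)cc2OC)c(OCc2ccccc2)c1
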